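28.7% of the free catalyst charged to this flask can be lost to the stray impurity, if each stray impurity takes one free catalyst. I call this the poison share: c(stray impurity) divided by c(free catalyst), both as charged. Time drops out of it if the two fall together, one for one.

| flask | starting material | gas phase | protic impurity | free catalyst | stray impurity | remark | time |
|---|---|---|---|---|---|---|---|
| maple | 0.40 M | 190 mM (held) | 0.040 M | 0.2 mol% | 0.23 mM | run made earlier |  |
| flask | 0.40 M | 190 mM (held) | 0.0800 M | 0.2 mol% | 0.23 mM |  | 5.0 min |

maple run (percent of the starting material charged)

| time / s | product / % | crystals / % |
|---|---|---|
| 10.0 | 2.7 | 0.4 |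
| 12.0 | 3.5 | 0.1 |
| 15.0 | 4.2 | 1.0 |
| 20.0 | 7.0 | 2.0 |
| 25.0 | 13.1 | 3.5 |
| 30.0 | 15.6 | 6.0 |

(readings scatter by 1 percentage point)

- amounts and yields of product count crystals too
- given per volume of solution although it is solid: crystals
- at the start none of the gas phase is in solution
- no earlier run changes the charge of protic impurity; that part of a forecast is a guess

- how much product and crystals together there is at 5.0 min, in percent of the starting material charged
- concentration of dissolved gas in solution at 5.0 min, in percent of saturation

1. First instants. In this flask no gas is in solution yet. Here c(free catalyst) is 0.800 mM and c(stray impurity) is 0.23 mM, which is less. So the stray impurity is the limiting reagent of that pair, and I expect 71.3% of the catalyst to stay free.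

2. Middle. The maple run has the same share, 28.7%. Its product, crystals counted, reads 2.7% at 10.0 s and 15.6% at 30.0 s: 5.78 times as much in 3.00 times the time, each reading with a scatter of 1 percentage point. Read so, the maple rate rises over those seconds, at that share.

3. End. This flask holds 0.0800 M of protic impurity, twice the maple charge and 20.0% of the starting material. No run varies it, so what it takes is a guess. My reckoning commits to the catalyst, not to a yield.

4. Forecast. It gives 82% and 90%, and says “catalyst poisoning is possible”.

5. Result. This flask gives 81.7% and 98.6%.

    gas phase ⇌ dissolved gas, rate k1*(csat - [dissolved gas]) (kL = 0.0610 /s)
    starting material + dissolved gas + free catalyst → free catalyst + product (k = 120 /M²/s)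
    crystals ⇌ product, rate k3*(cs3 - [product]) while solid is left; crystals form when [product] > cs3 (solubility = 5.50 mM, k = 0.0450 /s)
    free catalyst + stray impurity → spent catalyst (k = 1900 /M/s)
    starting material + protic impurity → quenched substrate (k = 0.0440 /M/s)

The yield forecast holds within its tolerance, and the saturation forecast lies 8.6 points low. Spent catalyst in this flask stands at 28.8%, against a poison share of 28.7%. The neighbouring flask with 0.10 M of starting material has the same loading, so its c(free catalyst) is 0.200 mM, less than its 0.23 mM of stray impurity. Its poison share is 115%. In that neighbouring flask free catalyst stands at 0%, spent catalyst at 100%, and 13.0% of the stray impurity is left. At 5.00 min, that neighbouring flask holds 0.807% of product.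

The numbers in the tables come from a simulation with made-up constants; noise was put on by code.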